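**Strategy**

Everything rests on the vicinal dioxygen array O1–C2–C(CH3)2–OH of the dihydrofuran ring (O1, C2, C3, C3a, C7a): it is traced back to a (3R)-2,2-dimethylchroman-3-ol whose pyran oxygen still sits on the gem-dimethyl carbon. In the key step the alcohol is triflated, the aryl ether oxygen shifts from C(CH3)2 to the carbinol carbon through an aryloxiranium ion (six- to five-membered ring contraction with inversion, expected to give 2S), and water caps the tertiary cation as the 2-hydroxypropan-2-yl group. The chromanol comes from a propargyl Claisen chromene by Jacobsen epoxidation and hydride opening; a one-pot desilylation/Sonogashira/cycloisomerisation with 2-geranyl-4-iodoresorcinol then builds the benzofuran.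

Key step: step 7

Remark: the chromane is numbered O1, C2, C3, C4, C4a–C8a and the dihydrobenzofuran O1, C2, C3, C3a–C7a; the sense of induction in step 5 is assigned by analogy with the parent 2,2-dimethyl-2H-chromene.

**Route**

Step 1
Reactants: 1 3,5-dihydroxybenzaldehyde (2 equiv); 2 3-chloro-3-methylbut-1-yne
Product: 3 3-hydroxy-5-[(2-methylbut-3-yn-2-yl)oxy]benzaldehyde
Conditions: DBU, CuCl2·2H2O (cat.), MeCN, 0 °C
Reagents that add atoms: none
Why: Copper-catalysed O-propargylation of a phenol with a tertiary propargylic chloride (substitution through a copper allenylidene); the excess of the symmetrical diol 1 should hold the reaction at the mono-ether, and unreacted 1 is recovered.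

Step 2
Reactants: 3 3-hydroxy-5-[(2-methylbut-3-yn-2-yl)oxy]benzaldehyde
Product: 4 3-[(2-methylbut-3-yn-2-yl)oxy]-5-[(triisopropylsilyl)oxy]benzaldehyde
Conditions: TIPSCl, imidazole, DMF, 20 °C
Reagents that add atoms: triisopropylsilyl chloride, CC(C)[Si](Cl)(C(C)C)C(C)C
Why: Silyl ether formation on the remaining phenol; the bulky triisopropylsilyl group is chosen to survive heat, amide base, peracid, hydride and triflic anhydride and to leave with fluoride at the end.

Step 3
Reactants: 4 3-[(2-methylbut-3-yn-2-yl)oxy]-5-[(triisopropylsilyl)oxy]benzaldehyde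
Product: 6 2,2-dimethyl-7-[(triisopropylsilyl)oxy]-2H-chromene-5-carbaldehyde, via allenylphenol 5 (not isolated)
Conditions: N,N-diethylaniline, 180 °C
Reagents that add atoms: none
Why: Aromatic propargyl Claisen rearrangement ([3,3]) followed by enolisation, 1,5-hydrogen shift and oxa-6π electrocyclisation gives the 2H-chromene; the migration terminus para to the silyloxy group and ortho to the electron-withdrawing formyl group is the one both substituents favour, which should place the formyl group at C5.

Step 4
Reactants: 6 2,2-dimethyl-7-[(triisopropylsilyl)oxy]-2H-chromene-5-carbaldehyde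
Product: 7 [(5-ethynyl-2,2-dimethyl-2H-chromen-7-yl)oxy]tri(propan-2-yl)silane
Conditions: TMSCHN2, LDA, THF, −78 → 20 °C
Reagents that add atoms: (trimethylsilyl)diazomethane, C[Si](C)(C)C=[N+]=[N-]
Why: Colvin rearrangement: the lithiated diazo reagent adds to the non-enolisable aldehyde, Peterson-type elimination gives a diazoalkene, and the alkylidene carbene formed on loss of N2 undergoes 1,2-hydrogen shift to the terminal alkyne, without the methanolic base that could cleave the aryl silyl ether.

Step 5
Reactants: 7 [(5-ethynyl-2,2-dimethyl-2H-chromen-7-yl)oxy]tri(propan-2-yl)silane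
Product: 8 (3R,4R)-3,4-epoxy-5-ethynyl-2,2-dimethyl-7-[(triisopropylsilyl)oxy]chromane
Conditions: (R,R)-N,N'-bis(3,5-di-tert-butylsalicylidene)-1,2-cyclohexanediaminomanganese chloride [(R,R)-(salen)MnCl, trivalent manganese] (5 mol%), mCPBA, NMO, CH2Cl2, −78 °C
Reagents that add atoms: 3-chloroperbenzoic acid (mCPBA), O=C(OO)c1cccc(Cl)c1
Why: Jacobsen–Katsuki epoxidation, for which cis-configured 2,2-dimethyl-2H-chromenes are the best substrate class; both new stereocentres are set by the catalyst (reagent control), the (R,R)-complex being expected to give the (3R,4R)-epoxide as with the parent chromene, and the anhydrous peracid protocol at −78 °C should leave the terminal alkyne untouched.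

Step 6
Reactants: 8 (3R,4R)-3,4-epoxy-5-ethynyl-2,2-dimethyl-7-[(triisopropylsilyl)oxy]chromane
Product: 9 (3R)-5-ethynyl-2,2-dimethyl-7-[(triisopropylsilyl)oxy]chroman-3-ol
Conditions: LiAlH4, THF, 0 °C; aqueous Rochelle salt work-up
Reagents that add atoms: none
Why: Regioselective SN2 hydride opening of the epoxide at the benzylic C4, which is activated and unhindered whereas C3 is neopentyl; C3 is not touched, so its R configuration is kept while C4 becomes CH2.

Step 7
Reactants: 9 (3R)-5-ethynyl-2,2-dimethyl-7-[(triisopropylsilyl)oxy]chroman-3-ol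
Product: 11 2-{(2S)-4-ethynyl-6-[(triisopropylsilyl)oxy]-2,3-dihydro-1-benzofuran-2-yl}propan-2-ol, via triflate 10 (not isolated)
Conditions: Tf2O, 2,6-lutidine, CH2Cl2, −78 °C; then THF/H2O, NaHCO3, −78 → 20 °C
Reagents that add atoms: water, O; trifluoromethanesulfonic anhydride, O=S(=O)(OS(=O)(=O)C(F)(F)F)C(F)(F)F (its CF3SO2 group is carried by intermediate 10 only)
Why: The secondary triflate 10 should ionise with anchimeric assistance: in the half-chair with a pseudo-equatorial triflate the C2–O1 ring bond is antiperiplanar to C3–OTf, so the aryl ether oxygen displaces triflate from the rear to give a bicyclic aryloxiranium ion, which opens at the tertiary carbon, where water adds. The closest known reaction type is the semipinacol-like 1,2-aryloxy shift (Wagner–Meerwein-type ring contraction) of activated 2,2-dimethylchroman-3-ols to 2-substituted 2,3-dihydrobenzofurans. The five-membered ring (O1, C2, C3, C3a, C7a) is closed by an intramolecular SN2 displacement (3-exo-tet closure to the oxiranium ion, then cleavage of the O–C(CH3)2 bond), so the six-membered pyran contracts by one atom and the expelled carbon becomes the carbinol carbon of the side chain. The new C2 stereocentre is controlled by the substrate: the displacement is stereospecific with inversion at the carbinol carbon, so the (3R)-alcohol should give the (2S)-dihydrobenzofuran. The step needs oxygen migration to win over hydride or methyl shift and over E2 loss to the chromene, and water capture to win over E1 loss to the isopropenyl compound; the gem-dimethyl group on C2 secures the first (tertiary migration origin, no direct substitution at the neopentyl C3), and the hindered base, low temperature and buffered aqueous quench are meant to secure the second.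

Step 8
Reactants: 12 resorcinol
Product: 13 1,3-bis(methoxymethoxy)benzene
Conditions: MOMCl, i-Pr2NEt, CH2Cl2, 0 → 20 °C
Reagents that add atoms: chloromethyl methyl ether, COCCl
Why: Formation of the two methoxymethyl acetals, which serve as directing groups for both metalations and come off under mild acid.

Step 9
Reactants: 13 1,3-bis(methoxymethoxy)benzene; 14 geranyl bromide
Product: 15 2-[(2E)-3,7-dimethylocta-2,6-dien-1-yl]-1,3-bis(methoxymethoxy)benzene
Conditions: n-BuLi, THF, 0 °C; CuI (20 mol%), then 14, −40 → 20 °C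
Reagents that add atoms: none
Why: Directed ortho-metalation at C2, the position between the two acetal oxygens, followed by copper-mediated SN2 allylation with geranyl bromide, which should keep the E-alkene and the linear attachment.

Step 10
Reactants: 15 2-[(2E)-3,7-dimethylocta-2,6-dien-1-yl]-1,3-bis(methoxymethoxy)benzene
Product: 16 2-[(2E)-3,7-dimethylocta-2,6-dien-1-yl]-4-iodo-1,3-bis(methoxymethoxy)benzene
Conditions: n-BuLi, TMEDA, Et2O, 0 °C; then I2, THF, −78 °C
Reagents that add atoms: iodine, II
Why: Second directed ortho-metalation next to an acetal oxygen (the two open sites are equivalent by symmetry) and iodinolysis of the aryllithium; at −78 °C iodine should react with the carbanion far faster than with the trisubstituted alkenes.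

Step 11
Reactants: 16 2-[(2E)-3,7-dimethylocta-2,6-dien-1-yl]-4-iodo-1,3-bis(methoxymethoxy)benzene
Product: 17 2-[(2E)-3,7-dimethylocta-2,6-dien-1-yl]-4-iodobenzene-1,3-diol
Conditions: HCl (2 M aq.), MeOH, 40 °C
Reagents that add atoms: none
Why: Acid-catalysed acetal cleavage (transacetalisation to methanol) under mild conditions that should leave the geranyl chain uncyclised and the aryl iodide intact.

Step 12
Reactants: 11 2-{(2S)-4-ethynyl-6-[(triisopropylsilyl)oxy]-2,3-dihydro-1-benzofuran-2-yl}propan-2-ol; 17 2-[(2E)-3,7-dimethylocta-2,6-dien-1-yl]-4-iodobenzene-1,3-diol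
Product: 20 (2S)-4-{7-[(2E)-3,7-dimethylocta-2,6-dien-1-yl]-6-hydroxy-1-benzofuran-2-yl}-2-(2-hydroxypropan-2-yl)-2,3-dihydro-1-benzofuran-6-ol (CNP0312668.2), via alkynylphenol 18 (not isolated), via diarylalkyne 19 (not isolated)
Conditions: Bu4NF (1 equiv), THF, 0 °C; then 17, PdCl2(PPh3)2 (5 mol%), CuI (10 mol%), Et3N, DMF, 70 °C
Reagents that add atoms: none
Why: Fluoride cleaves the aryl silyl ether, then Sonogashira coupling of the terminal alkyne with the ortho-iodophenol and 5-endo-dig hydroalkoxylation by the only hydroxyl ortho to the alkyne form the 2-arylbenzofuran; no stereocentre is touched.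

**Compound list**

1 | 3,5-dihydroxybenzaldehyde | O=Cc1cc(O)cc(O)c1 | starting material
2 | 3-chloro-3-methylbut-1-yne | C#CC(C)(C)Cl | starting material
3 | 3-hydroxy-5-[(2-methylbut-3-yn-2-yl)oxy]benzaldehyde | O=Cc1cc(O)cc(OC(C)(C)C#C)c1 | intermediate
4 | 3-[(2-methylbut-3-yn-2-yl)oxy]-5-[(triisopropylsilyl)oxy]benzaldehyde | O=Cc1cc(OC(C)(C)C#C)cc(O[Si](C(C)C)(C(C)C)C(C)C)c1 | intermediate
5 | 3-hydroxy-2-(3-methylbuta-1,2-dien-1-yl)-5-[(triisopropylsilyl)oxy]benzaldehyde (allenylphenol) | O=Cc1cc(O[Si](C(C)C)(C(C)C)C(C)C)cc(O)c1C=C=C(C)C | intermediate (formed in the flask, not isolated)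
6 | 2,2-dimethyl-7-[(triisopropylsilyl)oxy]-2H-chromene-5-carbaldehyde | O=Cc1cc(O[Si](C(C)C)(C(C)C)C(C)C)cc2OC(C)(C)C=Cc12 | intermediate
7 | [(5-ethynyl-2,2-dimethyl-2H-chromen-7-yl)oxy]tri(propan-2-yl)silane | C#Cc1cc(O[Si](C(C)C)(C(C)C)C(C)C)cc2OC(C)(C)C=Cc12 | intermediate
8 | (3R,4R)-3,4-epoxy-5-ethynyl-2,2-dimethyl-7-[(triisopropylsilyl)oxy]chromane | C#Cc1cc(O[Si](C(C)C)(C(C)C)C(C)C)cc2OC(C)(C)[C@@H]3O[C@@H]3c12 | intermediate
9 | (3R)-5-ethynyl-2,2-dimethyl-7-[(triisopropylsilyl)oxy]chroman-3-ol | C#Cc1cc(O[Si](C(C)C)(C(C)C)C(C)C)cc2OC(C)(C)[C@H](O)Cc12 | intermediate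
10 | (3R)-5-ethynyl-2,2-dimethyl-7-[(triisopropylsilyl)oxy]chroman-3-yl trifluoromethanesulfonate | C#Cc1cc(O[Si](C(C)C)(C(C)C)C(C)C)cc2OC(C)(C)[C@H](OS(=O)(=O)C(F)(F)F)Cc12 | intermediate (formed in the flask, not isolated)
11 | 2-{(2S)-4-ethynyl-6-[(triisopropylsilyl)oxy]-2,3-dihydro-1-benzofuran-2-yl}propan-2-ol | C#Cc1cc(O[Si](C(C)C)(C(C)C)C(C)C)cc2c1C[C@@H](C(C)(C)O)O2 | intermediate
12 | resorcinol (benzene-1,3-diol) | Oc1cccc(O)c1 | starting material
13 | 1,3-bis(methoxymethoxy)benzene | COCOc1cccc(OCOC)c1 | intermediate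
14 | geranyl bromide, (2E)-1-bromo-3,7-dimethylocta-2,6-diene | CC(C)=CCC/C(C)=C/CBr | starting material
15 | 2-[(2E)-3,7-dimethylocta-2,6-dien-1-yl]-1,3-bis(methoxymethoxy)benzene | CC(C)=CCC/C(C)=C/Cc1c(OCOC)cccc1OCOC | intermediate
16 | 2-[(2E)-3,7-dimethylocta-2,6-dien-1-yl]-4-iodo-1,3-bis(methoxymethoxy)benzene | CC(C)=CCC/C(C)=C/Cc1c(OCOC)ccc(I)c1OCOC | intermediate
17 | 2-[(2E)-3,7-dimethylocta-2,6-dien-1-yl]-4-iodobenzene-1,3-diol | CC(C)=CCC/C(C)=C/Cc1c(O)ccc(I)c1O | intermediate
18 | (2S)-4-ethynyl-2-(2-hydroxypropan-2-yl)-2,3-dihydro-1-benzofuran-6-ol (alkynylphenol) | C#Cc1cc(O)cc2c1C[C@@H](C(C)(C)O)O2 | intermediate (formed in the flask, not isolated)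
19 | (2S)-4-({3-[(2E)-3,7-dimethylocta-2,6-dien-1-yl]-2,4-dihydroxyphenyl}ethynyl)-2-(2-hydroxypropan-2-yl)-2,3-dihydro-1-benzofuran-6-ol (diarylalkyne) | CC(C)=CCC/C(C)=C/Cc1c(O)ccc(C#Cc2cc(O)cc3c2C[C@@H](C(C)(C)O)O3)c1O | intermediate (formed in the flask, not isolated)
20 | (2S)-4-{7-[(2E)-3,7-dimethylocta-2,6-dien-1-yl]-6-hydroxy-1-benzofuran-2-yl}-2-(2-hydroxypropan-2-yl)-2,3-dihydro-1-benzofuran-6-ol (CNP0312668.2) | CC(C)=CCC/C(C)=C/Cc1c(O)ccc2cc(-c3cc(O)cc4c3C[C@@H](C(C)(C)O)O4)oc12 | target

**Step count**

Total: 12 steps. Longest linear sequence: 8 steps (steps 1–7, then step 12); steps 8–11 form the second branch.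

**Steps most likely to fail**

1. Step 7. Proton loss from the aryloxiranium ion (E1) or base-induced elimination of the triflate may outrun capture by water. The fallback sets out from 9 and accepts the elimination. The contraction is run without water (Tf2O, 2,6-di-tert-butyl-4-methylpyridine, CH2Cl2, −78 → 0 °C), so that the ion loses a methyl proton and gives {[(2S)-4-ethynyl-2-(prop-1-en-2-yl)-2,3-dihydro-1-benzofuran-6-yl]oxy}tri(propan-2-yl)silane F1. The tertiary C–O bond is then made separately by Markovnikov hydration of the 1,1-disubstituted alkene through hydrogen-atom transfer (Mukaiyama hydration: Co(acac)2, i.e. cobalt bis(acetylacetonate), PhSiH3, O2, i-PrOH/THF, 20 °C). The terminal alkyne should respond to this much more slowly. The fallback comes back to the route at 11.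

2. Step 3. The rearrangement may go toward the carbon between the two oxygen substituents and give the regioisomeric chromene. The fallback sets out from 1 and fixes the site by halogenation. NBS in MeCN at −20 °C should brominate para to one hydroxyl and ortho to the other, the usual site for resorcinols, giving 2-bromo-3,5-dihydroxybenzaldehyde F2. Stille coupling with tributyl(3-methylbut-2-en-1-yl)stannane (Pd(PPh3)4, DMF, 90 °C) gives 3,5-dihydroxy-2-(3-methylbut-2-en-1-yl)benzaldehyde F3. Oxidative cyclisation with DDQ (1,4-dioxane, 80 °C; ortho-quinone methide, then oxa-6π closure onto the only hydroxyl next to the prenyl group) gives 7-hydroxy-2,2-dimethyl-2H-chromene-5-carbaldehyde F4. Silylation (TIPSCl, imidazole, DMF) comes back to the route at 6.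

3. Step 12. Oxidative addition into the electron-rich, unprotected iodoresorcinol may be slow, so that oxidative homocoupling of the alkyne takes over in the fluoride-containing medium. The fallback sets out from 16 and 11 and couples the protected partners. Ordinary Sonogashira conditions (PdCl2(PPh3)2, CuI, Et3N, THF, 50 °C) should give 2-[(2S)-4-({3-[(2E)-3,7-dimethylocta-2,6-dien-1-yl]-2,4-bis(methoxymethoxy)phenyl}ethynyl)-6-[(triisopropylsilyl)oxy]-2,3-dihydro-1-benzofuran-2-yl]propan-2-ol F5. HCl/MeOH at 40 °C frees the two phenols to give 2-[(2E)-3,7-dimethylocta-2,6-dien-1-yl]-4-({(2S)-2-(2-hydroxypropan-2-yl)-6-[(triisopropylsilyl)oxy]-2,3-dihydro-1-benzofuran-4-yl}ethynyl)benzene-1,3-diol F6. Bu4NF in THF at 60 °C then removes the silyl group and closes the furan ring by fluoride-promoted 5-endo-dig cyclisation, which arrives at 20.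

**Further compounds**

F1 | step 7 | {[(2S)-4-ethynyl-2-(prop-1-en-2-yl)-2,3-dihydro-1-benzofuran-6-yl]oxy}tri(propan-2-yl)silane | C#Cc1cc(O[Si](C(C)C)(C(C)C)C(C)C)cc2c1C[C@@H](C(C)=C)O2
F2 | step 3 | 2-bromo-3,5-dihydroxybenzaldehyde | O=Cc1cc(O)cc(O)c1Br
F3 | step 3 | 3,5-dihydroxy-2-(3-methylbut-2-en-1-yl)benzaldehyde | O=Cc1cc(O)cc(O)c1CC=C(C)C
F4 | step 3 | 7-hydroxy-2,2-dimethyl-2H-chromene-5-carbaldehyde | O=Cc1cc(O)cc2OC(C)(C)C=Cc12
F5 | step 12 | 2-[(2S)-4-({3-[(2E)-3,7-dimethylocta-2,6-dien-1-yl]-2,4-bis(methoxymethoxy)phenyl}ethynyl)-6-[(triisopropylsilyl)oxy]-2,3-dihydro-1-benzofuran-2-yl]propan-2-ol | CC(C)=CCC/C(C)=C/Cc1c(OCOC)ccc(C#Cc2cc(O[Si](C(C)C)(C(C)C)C(C)C)cc3c2C[C@@H](C(C)(C)O)O3)c1OCOC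
F6 | step 12 | 2-[(2E)-3,7-dimethylocta-2,6-dien-1-yl]-4-({(2S)-2-(2-hydroxypropan-2-yl)-6-[(triisopropylsilyl)oxy]-2,3-dihydro-1-benzofuran-4-yl}ethynyl)benzene-1,3-diol | CC(C)=CCC/C(C)=C/Cc1c(O)ccc(C#Cc2cc(O[Si](C(C)C)(C(C)C)C(C)C)cc3c2C[C@@H](C(C)(C)O)O3)c1O
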